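## The problem

The target is a doubly angeloylated bisabolane bis-epoxide. A cyclohexane ring (C1–C6) is joined at C1, through the 1,1-disubstituted alkene C7=C14, to the chain C8–C11 with two methyl groups on C11. Seven stereocentres must be set: C1–C5 are contiguous on the ring, with the C1 side chain, the C2 hydroxyl, the C3 angelate and the C4–C5 epoxide oxygen all on one face, and C8 and C10 lie on the chain. On the ring, C1 can steer reagents only to the opposite face, so the cis oxygen at C2 needs an inversion, whereas a free C3 hydroxyl can deliver the epoxide oxygen to its own face. On the chain, C8 and C10 are insulated from the ring by the sp2 carbon C7, so one of them needs reagent control and the other can be relayed 1,3 from it. The fragile groups are the two trisubstituted epoxides (acid), the two angelates (Z to E isomerisation to tiglates, methanolysis) and the free C2 hydroxyl cis to the C3 ester (acyl migration under base); in addition O2 must be told from O3 and O8 from O10. The feature that opens the key step is the 1,3-relationship of the C8 and C10 oxygens across C9, with C8 bound to the vinylic carbon C7. That is the pattern left by an isoxazoline made from a nitrile oxide at C8 (the oxidised methyl of an isopropenyl group) and the vinyl group of 2-methylbut-3-en-2-ol, which brings C9, C10, C11, both methyls and the C11 oxygen in one piece.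

## Retrosynthesis

**O2–Si bond.** The target 26 is traced to its C2 triethylsilyl ether 25. The hydroxyl next to the C3 angelate is unveiled last so that no basic step meets the cis hydroxy ester. A silyl ether is preferred to an ester or benzyl-type ether because buffered fluoride removes it without touching angelates. The forward step must spare two epoxides.

**O–C10 bond of the side-chain epoxide.** 25 is opened to the 10,11-diol 23 by way of the C10 mesylate 24. Epoxidising a C10=C11 alkene would need an external chiral oxidant to choose a face far from any stereocentre and to ignore the other alkenes. The diol route takes C10 from an earlier stereocentre and inverts it, so 23 must be 10S. The forward step needs sulfonylation of the one secondary hydroxyl and SN2 closure.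

**Acyl–oxygen bonds at O8 and O10.** The C8 angelate of 23 is traced through the O10 acetate 22 to alcohol 21, in which O8 is free and O10 is acetylated. This removes the one difficult oxygen pair of the chain from the problem. The forward steps need an angeloylation that does not isomerise the Z alkene and a methanolysis that takes an acetate before an angelate.

**C8–H bond together with the O10 acetyl group.** 21 is cut in the Evans–Tishchenko sense to β-hydroxy ketone 20 and acetaldehyde. A borohydride-based directed reduction would also give the anti relationship but would leave a triol whose O8 and O10 differ only in hindrance. The Tishchenko variant sets C8 from C10 and differentiates the oxygens in the same step.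

**N–O bond and C=N bond.** Ketone 20 is not made by an aldol reaction, which would require a regiodefined enolate of an α-methylene ketone and an enantioselective addition. It is unmasked from isoxazoline 18. The precursor hides the sensitive β-hydroxy enone until two steps before it is consumed.

**C8–C9 and O–C10 bonds (key disconnection).** 18 is cut to nitrile oxide 17 and 2-methylbut-3-en-2-ol 16. Against disconnections at C7–C8 or C1–C7, this one uses a carbon that carvone already carries as a methyl group and adds five chain atoms with the C10 and C11 oxygens in place. The precursor 17 has no chain stereocentre. The forward reaction must give the 5-substituted regioisomer and the 10S configuration.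

**Oxidation level at C8.** 17 goes back through hydroximoyl chloride 15, oxime 14, enal 13 and allylic alcohol 12 to the isopropenyl compound 11. No skeletal bond is cut. The demand is site selectivity of the allylic oxidation, which is why the ring alkene is already an epoxide and the only electron-rich alkene in 11 is the isopropenyl group.

**C3 ester bond and the two epoxide C–O bonds.** 11 is traced to epoxy alcohol 9 and then to allylic alcohol 8. In 8 the C3 hydroxyl is the only free hydroxyl, so it directs the epoxidation and is then angeloylated, while O2 is already silylated. The two ring oxygens are thus told apart by the order in which they are made, not by a selective reaction on a diol.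

**C3–H, O2–Si and C2–O bonds.** 8 comes from silyloxy enone 7 by 1,2-reduction, 7 from cis ketol 6, 6 by inversion of trans ketol 4, and 4 by α′-hydroxylation of (R)-carvone 1 through silyl dienol ether 2 and silyloxy ketone 3. Carvone supplies C1 in the right absolute configuration, the ring, the C4 methyl, the C4=C5 alkene and the isopropenyl group that becomes C7, C14 and C8.

## Roads not taken

Alternative 1: The ring would be closed at C3–C4. The acyclic aldehyde A2 carries the C1 and C2 stereocentres, a Weinreb amide as C7 and a Z alkenyl iodide as C4=C5. With CrCl2 and catalytic NiCl2 the alkenylchromium formed at C4 adds to the C3 aldehyde to give cyclohexenol A1 (Nozaki–Hiyama–Kishi cyclisation).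
- Merits: the ring, the C3 carbinol and a geometrically defined ring alkene arise in one mild, chemoselective step. O2 (ether) and O3 (free hydroxyl) leave the key step already distinguished. In this respect the road is better than the chosen one, which needs an inversion at C2 and an ordered silylation to reach the same point.
- Weak points: A2 has two adjacent stereocentres, one of them α to the aldehyde, that must be made by asymmetric synthesis instead of being bought. The configuration at C3 rests on a Felkin-versus-chelation balance in a cyclic transition state, so the all-cis result is not assured. Chromium is used in excess. A1 stops at a carboxyl-level C7, so the C14 methylene, all of C8–C11 and both chain stereocentres still lie ahead, next to an epimerisable C1.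
- Comparison: the chosen plan sets against the cleaner O2/O3 differentiation a ring taken ready-made from carvone and a key step spent on the chain, which is the harder half.

Alternative 2: The ring would be cut at C2–C3 and C1–C6. In triene A4 a diisopropylsilylene links the oxygen of a dienyl ether (C3=C4(Me)–C5=C6) to that of a Z β-silyloxy enone (C1=C2) that already carries the C7 ketone, the C8 silyl ether and the prenyl end. Heating gives the dioxasilolane-fused cyclohexene A3 by intramolecular Diels–Alder reaction.
- Merits: this is the most convergent road. All fifteen skeletal carbons, the ring alkene and the C1–C3 relationships arise in one step, and the Z dienophile geometry translates directly into the cis C1/C2 relation. On paper it is shorter than the chosen plan.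
- Weak points: A4 is a mixed bis-enol silyl acetal, which is hydrolytically fragile and hard to assemble from two different enol partners without scrambling or loss of enol ether geometry. The absolute sense of the cycloaddition must be induced by C8 across the C7 carbonyl, a weak relay. A three-atom tether on an E dienyl ether does not enforce the cis ring fusion. In A3 the silylene bridges O2 and O3 symmetrically, so they emerge undifferentiated. The C7 ketone must be methylenated between two epimerisable centres, and C10 would need a reagent-controlled epoxidation in competition with the ring alkene.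
- Comparison: the chosen plan is more linear. It sets against this a named controller for every stereocentre and ring oxygens that are differentiated from the start.

Alternative 3: The ring would be cut at C1–C6. The six-membered lactone A6 (C7 carbonyl, ring oxygen on C4, vinyl and methyl on C4) is converted into its silyl ketene acetal. Ireland–Claisen rearrangement through the ring-enforced boat transition state forms C1–C6, breaks C4–O and gives acid A5 with the C4=C5 alkene; the configuration of C4 is transferred to C1.
- Merits: the rearrangement is stereospecific and is probably the most predictable key step of the four, more so than a tartrate-controlled cycloaddition on a tertiary alkoxide. It forms the trisubstituted ring alkene and C1 together.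
- Weak points: A6 needs three contiguous stereocentres, including a fully substituted allylic ether carbon, and is harder to make than the ring it produces, which carvone offers directly. In A5 the oxygens O2 and O3 are identical silyl ethers and C7 is a carboxylic acid, so the differentiation problem, C14, C8–C11 and both chain stereocentres all remain. C1 is α to a carboxyl group during chain attachment.
- Comparison: the chosen plan gives up some stereochemical certainty in its key step. It sets against this that the key step solves the chain and not the ring, and that fewer carbon–carbon bonds remain to be made.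

Key step: step 10

Assumption (locants and names): from compound 9 onwards the locants of the target skeleton are used (ring C1 bears the chain, C2, C3, C4 bears the methyl, C5, C6; chain C7 with methylene C14, C8–C11). "Angelate" means (Z)-2-methylbut-2-enoate, and Cy stands for the (1S,2R,3R,4S,5S)-3-(angeloyloxy)-4,5-epoxy-4-methyl-2-(triethylsilyloxy)cyclohexyl group, with the bond to the chain, O2, O3 and the epoxide oxygen on one face.

Assumption (key step): the (S,S)-tartrate is taken to give the 10S adduct by analogy with primary allylic alcohols, where the (R,R)-ester leads to the 5R isoxazoline; if the tertiary alkoxide responds in the opposite sense, the (R,R)-ester is used.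

## Route

Step 1
Reactants: 1 (R)-carvone
Product: 4 trans-6-hydroxycarvone (5S,6S), via silyl dienol ether 2 (not isolated), via α-silyloxy ketone 3 (not isolated)
Conditions: LDA (LiN(iPr)2), THF, −78 °C, then TMSCl; mCPBA, NaHCO3, CH2Cl2, −20 °C; 1 M HCl, THF, 0 °C
Reagents that add atoms: 3-chloroperoxybenzoic acid, OOC(=O)c1cccc(Cl)c1
Why: Rubottom oxidation: kinetic α′-deprotonation gives the cross-conjugated silyl dienol ether 2, whose enol ether alkene is the most electron-rich and is epoxidised on the face away from the neighbouring isopropenyl group; silyl shift gives the trans silyloxy ketone 3 and dilute acid removes the trimethylsilyl group. The new C–O bond is therefore trans to the C1 substituent and is inverted in step 2.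

Step 2
Reactants: 4 trans-6-hydroxycarvone
Product: 6 cis-6-hydroxycarvone (5S,6R), via cis formate 5 (not isolated)
Conditions: HCO2H, PPh3, DIAD, THF, 0 °C to rt; then KHCO3 (cat.), MeOH, 0 °C
Reagents that add atoms: formic acid, OC=O
Why: Mitsunobu reaction: formate displaces the equatorial alkoxyphosphonium at the carbonyl-activated carbon by SN2 with inversion, which places the oxygen cis to the isopropenyl group. The α-keto formate 5 is labile enough to be methanolysed by KHCO3 at 0 °C, conditions chosen as too weakly basic to enolise the axial ketol back to the trans isomer.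

Step 3
Reactants: 6 cis-6-hydroxycarvone
Product: 7 cis-6-(triethylsilyloxy)carvone (5S,6R)
Conditions: TESCl, imidazole, DMAP (cat.), CH2Cl2, 0 °C
Reagents that add atoms: chlorotriethylsilane, CC[Si](Cl)(CC)CC
Why: Standard silylation of a secondary alcohol. Protecting O2 before O3 exists is what later distinguishes the two ring oxygens, and the silyl ether is configurationally more robust than the free ketol.

Step 4
Reactants: 7 cis-6-(triethylsilyloxy)carvone
Product: 8 all-cis allylic alcohol (1S,5S,6R)
Conditions: NaBH4, CeCl3·7H2O, MeOH, −78 °C
Reagents that add atoms: none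
Why: Luche reduction: the cerium salt steers borohydride to 1,2-addition, and hydride attacks the face opposite to both the α-silyloxy group (Felkin–Anh, anti to the α-oxygen) and the isopropenyl group, so the new C3 hydroxyl is cis to both.

Step 5
Reactants: 8 all-cis allylic alcohol
Product: 9 all-cis epoxy alcohol
Conditions: VO(acac)2 (cat.), t-BuOOH, CH2Cl2, 0 °C to rt
Reagents that add atoms: tert-butyl hydroperoxide, CC(C)(C)OO
Why: Vanadium-catalysed hydroxyl-directed epoxidation: the C3 allylic alcohol binds the vanadium alkyl peroxide and the oxygen is delivered to the C4=C5 face cis to O3, setting C4 and C5. The isopropenyl alkene has no free hydroxyl within reach and is left alone.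

Step 6
Reactants: 9 all-cis epoxy alcohol; 10 angelic acid
Product: 11 C3 angelate (isopropenyl compound Cy–C(CH3)=CH2)
Conditions: 2,4,6-trichlorobenzoyl chloride, Et3N, toluene, rt; then 9, 80 °C
Reagents that add atoms: none
Why: Yamaguchi esterification: the alcohol attacks the less hindered angeloyl carbonyl of the mixed anhydride, and leaving out a nucleophilic catalyst avoids the addition–elimination path that turns angelates into tiglates. No stereocentre is involved, and without an alkoxide base the epoxy alcohol cannot undergo Payne rearrangement.

Step 7
Reactants: 11 C3 angelate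
Product: 13 enal (C8 aldehyde), via allylic alcohol 12 (not isolated)
Conditions: SeO2 (cat.), t-BuOOH, CH2Cl2, rt; crude product, MnO2, CH2Cl2, rt
Reagents that add atoms: selenium dioxide, O=[Se]=O (transfers the oxygen atom); tert-butyl hydroperoxide, CC(C)(C)OO (reoxidant)
Why: Riley oxidation: SeO2 undergoes an ene reaction with the only electron-rich alkene left (the ring alkene is an epoxide, the angelate alkene is electron-poor) and the following 2,3-sigmatropic shift puts the oxygen on the methyl carbon C8. MnO2 then oxidises the primary allylic alcohol 12, so that alcohol and any aldehyde formed directly converge on 13.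

Step 8
Reactants: 13 enal
Product: 14 aldoxime (E)
Conditions: NH2OH·HCl, NaOAc, EtOH–H2O, 0 °C to rt
Reagents that add atoms: hydroxylamine hydrochloride, NO.Cl
Why: Oxime condensation of the only aldehyde under acetate buffering, which spares the epoxide, the silyl ether and the esters. The oxime geometry has no consequence for the next step.

Step 9
Reactants: 14 aldoxime
Product: 15 hydroximoyl chloride (Z)
Conditions: NCS, DMF, 0 °C to rt
Reagents that add atoms: N-chlorosuccinimide, O=C1CCC(=O)N1Cl
Why: C-chlorination of an aldoxime with N-chlorosuccinimide is the standard entry to hydroximoyl chlorides as nitrile oxide precursors. The electron-poor alkenes of the substrate should not compete, and the product is used crude.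

Step 10
Reactants: 15 hydroximoyl chloride; 16 2-methylbut-3-en-2-ol
Product: 18 isoxazoline (10S), via nitrile oxide 17 (not isolated)
Conditions: 16 (excess), Et2Zn, (S,S)-diisopropyl tartrate, CHCl3–1,4-dioxane, 0 °C; slow addition of 15
Reagents that add atoms: none
Why: This is a tartrate-modified, zinc alkoxide-directed nitrile oxide cycloaddition; the closest known reaction type is the same process with primary allylic alcohols. Et2Zn turns 16 and the tartrate into an ethylzinc alkoxide/zinc tartrate aggregate whose basic zinc–oxygen bond removes HCl from 15, so nitrile oxide 17 is generated already bound through its oxygen to zinc beside the alkene. The cycloaddition is a concerted, suprafacial [3+2] process in which the dipole carbon C8 bonds to the unsubstituted alkene terminus C9 and the dipole oxygen to C10, so the isoxazoline ring is closed by cycloaddition in one event and not by a separate ring-closing step. The only new stereocentre, C10, is set by the tartrate, which fixes the two zinc atoms bridging the alkoxide oxygen and the dipole oxygen and exposes one alkene face; the (S,S)-ester is chosen for 10S, and the ring stereocentres are too remote to interfere. Regioselectivity for the 5-substituted isoxazoline is that normal for a monosubstituted alkene and is reinforced by the zinc tether. Chemoselectivity over dimerisation of 17 to the furoxan and over addition to the electron-poor C7=C14 or angelate alkenes relies on slow addition of 15 to an excess of the zinc alkoxide, which accelerates only the desired pairing. Facial selectivity is what the step needs most, because C10 later relays C8 and becomes the epoxide carbon.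

Step 11
Reactants: 18 isoxazoline
Product: 20 β′-hydroxy enone (10S), via hydroxy ketimine 19 (not isolated)
Conditions: SmI2, THF, 0 °C; then B(OH)3, MeOH–H2O, rt
Reagents that add atoms: water, O
Why: Reductive N–O cleavage of an alkenyl-conjugated 2-isoxazoline by two single-electron transfers from SmI2 gives the N-unsubstituted hydroxy ketimine 19, which boric acid hydrolyses under conditions too mild for retro-aldol cleavage or dehydration. C10 is untouched; the isoxazoline has served as a masked aldol between C8 and C10.

Step 12
Reactants: 20 β′-hydroxy enone
Product: 21 anti hydroxy acetate (8S,10S; O8 free, O10 acetylated)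
Conditions: SmI2 (cat.), CH3CHO, THF, −10 °C
Reagents that add atoms: acetaldehyde, CC=O
Why: Evans–Tishchenko reduction: the C10 hydroxyl forms a hemiacetal with acetaldehyde, whose samarium alkoxide chelates the C8 ketone in a chair-like bicyclic transition state and delivers hydride intramolecularly to the carbonyl carbon. The new C8 hydroxyl is therefore anti to O10 (8S from 10S) and the C7=C14 alkene is not reduced. The hydride donor ends as the O10 acetate, which leaves O8 as the only free secondary hydroxyl.

Step 13
Reactants: 21 anti hydroxy acetate; 10 angelic acid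
Product: 22 C8 angelate C10 acetate
Conditions: 2,4,6-trichlorobenzoyl chloride, Et3N, toluene, rt; then 21, 80 °C
Reagents that add atoms: none
Why: Yamaguchi esterification as in step 6. Only the secondary allylic O8–H is acylated, because the C11 hydroxyl is tertiary and O10 is blocked. The amine is consumed in forming the anhydride, so the acylation stage runs without free base, which disfavours 1,3-migration of the acetyl group.

Step 14
Reactants: 22 C8 angelate C10 acetate
Product: 23 C8 angelate 10,11-diol (8S,10S)
Conditions: K2CO3 (cat.), MeOH, 0 °C
Reagents that add atoms: none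
Why: Transesterification: an unhindered acetate assisted by the neighbouring tertiary hydroxyl should be methanolysed far faster than the two hindered, conjugated angelates, so brief exposure at 0 °C is expected to free only O10.

Step 15
Reactants: 23 C8 angelate 10,11-diol
Product: 25 bis-epoxide triethylsilyl ether (8S,10R), via C10 mesylate 24 (not isolated)
Conditions: MsCl, Et3N, CH2Cl2, 0 °C; then K2CO3, MeOH, 0 °C
Reagents that add atoms: none
Why: The secondary C10 hydroxyl is sulfonylated selectively (the C11 hydroxyl is tertiary), and the C11 alkoxide then displaces the mesylate in a 3-exo-tet SN2 closure with inversion at C10, turning 10S into the 10R epoxide of the target. This is the classical conversion of a secondary–tertiary 1,2-diol into a trisubstituted epoxide.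

Step 16
Reactants: 25 bis-epoxide triethylsilyl ether
Product: 26 CNP0296086.3 (target)
Conditions: HF·pyridine, pyridine, THF, 0 °C
Reagents that add atoms: none
Why: Fluoride-mediated cleavage of the triethylsilyl ether with pyridine-buffered HF·pyridine. The medium is not basic enough to move the C3 angelate to O2 and, at 0 °C, should not be acidic enough to open the epoxides; no stereocentre is affected.

## Compound list

1 | (R)-carvone, (5R)-2-methyl-5-(prop-1-en-2-yl)cyclohex-2-en-1-one | CC1=CC[C@H](CC1=O)C(C)=C | starting material
2 | trimethyl{[(3R)-6-methyl-3-(prop-1-en-2-yl)cyclohexa-1,5-dien-1-yl]oxy}silane (kinetic silyl dienol ether of 1; formed in the flask) | C=C(C)[C@@H]1CC=C(C)C(O[Si](C)(C)C)=C1 | intermediate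
3 | (5S,6S)-2-methyl-5-(prop-1-en-2-yl)-6-(trimethylsilyloxy)cyclohex-2-en-1-one (trans; formed in the flask) | C=C(C)[C@@H]1CC=C(C)C(=O)[C@H]1O[Si](C)(C)C | intermediate
4 | (5S,6S)-6-hydroxy-2-methyl-5-(prop-1-en-2-yl)cyclohex-2-en-1-one (trans-6-hydroxycarvone) | C=C(C)[C@@H]1CC=C(C)C(=O)[C@H]1O | intermediate
5 | (5S,6R)-6-(formyloxy)-2-methyl-5-(prop-1-en-2-yl)cyclohex-2-en-1-one (cis formate; formed in the flask) | C=C(C)[C@@H]1CC=C(C)C(=O)[C@@H]1OC=O | intermediate
6 | (5S,6R)-6-hydroxy-2-methyl-5-(prop-1-en-2-yl)cyclohex-2-en-1-one (cis-6-hydroxycarvone) | C=C(C)[C@@H]1CC=C(C)C(=O)[C@@H]1O | intermediate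
7 | (5S,6R)-2-methyl-5-(prop-1-en-2-yl)-6-(triethylsilyloxy)cyclohex-2-en-1-one | C=C(C)[C@@H]1CC=C(C)C(=O)[C@@H]1O[Si](CC)(CC)CC | intermediate
8 | (1S,5S,6R)-2-methyl-5-(prop-1-en-2-yl)-6-(triethylsilyloxy)cyclohex-2-en-1-ol (hydroxyl, silyloxy and isopropenyl groups all cis) | C=C(C)[C@@H]1CC=C(C)[C@H](O)[C@@H]1O[Si](CC)(CC)CC | intermediate
9 | (1S,2R,3R,4R,5S)-4,5-epoxy-4-methyl-1-(prop-1-en-2-yl)-2-(triethylsilyloxy)cyclohexan-3-ol (target locants; isopropenyl, O2, O3 and epoxide oxygen all cis; C4 is formally R only because the free C3 hydroxyl changes the CIP ranking) | C=C(C)[C@@H]1C[C@@H]2O[C@]2(C)[C@H](O)[C@@H]1O[Si](CC)(CC)CC | intermediate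
10 | angelic acid, (Z)-2-methylbut-2-enoic acid | C/C=C(/C)C(=O)O | starting material
11 | (1S,2R,3R,4S,5S)-4,5-epoxy-4-methyl-1-(prop-1-en-2-yl)-2-(triethylsilyloxy)cyclohexan-3-yl angelate (Cy–C(CH3)=CH2) | C=C(C)[C@@H]1C[C@@H]2O[C@]2(C)[C@H](OC(=O)/C(C)=C\C)[C@@H]1O[Si](CC)(CC)CC | intermediate
12 | 2-Cy-prop-2-en-1-ol (C8 allylic alcohol; formed in the flask) | C=C(CO)[C@@H]1C[C@@H]2O[C@]2(C)[C@H](OC(=O)/C(C)=C\C)[C@@H]1O[Si](CC)(CC)CC | intermediate
13 | 2-Cy-prop-2-enal | C=C(C=O)[C@@H]1C[C@@H]2O[C@]2(C)[C@H](OC(=O)/C(C)=C\C)[C@@H]1O[Si](CC)(CC)CC | intermediate
14 | (E)-2-Cy-prop-2-enal oxime | C=C(/C=N/O)[C@@H]1C[C@@H]2O[C@]2(C)[C@H](OC(=O)/C(C)=C\C)[C@@H]1O[Si](CC)(CC)CC | intermediate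
15 | (Z)-N-hydroxy-2-Cy-prop-2-enimidoyl chloride | C=C(/C(Cl)=N/O)[C@@H]1C[C@@H]2O[C@]2(C)[C@H](OC(=O)/C(C)=C\C)[C@@H]1O[Si](CC)(CC)CC | intermediate
16 | 2-methylbut-3-en-2-ol | C=CC(C)(C)O | starting material
17 | 2-Cy-prop-2-enenitrile N-oxide (formed in the flask) | C=C(C#[N+][O-])[C@@H]1C[C@@H]2O[C@]2(C)[C@H](OC(=O)/C(C)=C\C)[C@@H]1O[Si](CC)(CC)CC | intermediate
18 | 2-[(5S)-3-(1-Cy-ethenyl)-4,5-dihydro-1,2-oxazol-5-yl]propan-2-ol (isoxazoline C5 = C10) | C=C(C1=NO[C@H](C(C)(C)O)C1)[C@@H]2C[C@@H]3O[C@]3(C)[C@H](OC(=O)/C(C)=C\C)[C@@H]2O[Si](CC)(CC)CC | intermediate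
19 | (5S)-3-imino-6-methyl-2-Cy-hept-1-ene-5,6-diol (formed in the flask) | C=C(C(=N)C[C@H](O)C(C)(C)O)[C@@H]1C[C@@H]2O[C@]2(C)[C@H](OC(=O)/C(C)=C\C)[C@@H]1O[Si](CC)(CC)CC | intermediate
20 | (5S)-5,6-dihydroxy-6-methyl-2-Cy-hept-1-en-3-one | C=C(C(=O)C[C@H](O)C(C)(C)O)[C@@H]1C[C@@H]2O[C@]2(C)[C@H](OC(=O)/C(C)=C\C)[C@@H]1O[Si](CC)(CC)CC | intermediate
21 | (3S,5S)-3,6-dihydroxy-6-methyl-2-Cy-hept-1-en-5-yl acetate (heptene C3 = C8, C5 = C10; anti) | C=C([C@@H](O)C[C@H](OC(C)=O)C(C)(C)O)[C@@H]1C[C@@H]2O[C@]2(C)[C@H](OC(=O)/C(C)=C\C)[C@@H]1O[Si](CC)(CC)CC | intermediate
22 | (3S,5S)-5-acetoxy-6-hydroxy-6-methyl-2-Cy-hept-1-en-3-yl angelate | C=C([C@@H](OC(=O)/C(C)=C\C)C[C@H](OC(C)=O)C(C)(C)O)[C@@H]1C[C@@H]2O[C@]2(C)[C@H](OC(=O)/C(C)=C\C)[C@@H]1O[Si](CC)(CC)CC | intermediate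
23 | (3S,5S)-5,6-dihydroxy-6-methyl-2-Cy-hept-1-en-3-yl angelate | C=C([C@@H](OC(=O)/C(C)=C\C)C[C@H](O)C(C)(C)O)[C@@H]1C[C@@H]2O[C@]2(C)[C@H](OC(=O)/C(C)=C\C)[C@@H]1O[Si](CC)(CC)CC | intermediate
24 | (3S,5S)-6-hydroxy-6-methyl-5-(methylsulfonyloxy)-2-Cy-hept-1-en-3-yl angelate (formed in the flask) | C=C([C@@H](OC(=O)/C(C)=C\C)C[C@H](OS(C)(=O)=O)C(C)(C)O)[C@@H]1C[C@@H]2O[C@]2(C)[C@H](OC(=O)/C(C)=C\C)[C@@H]1O[Si](CC)(CC)CC | intermediate
25 | (3S)-4-[(2R)-3,3-dimethyloxiran-2-yl]-2-Cy-but-1-en-3-yl angelate | C=C([C@H](C[C@H]1OC1(C)C)OC(=O)/C(C)=C\C)[C@@H]1C[C@@H]2O[C@]2(C)[C@H](OC(=O)/C(C)=C\C)[C@@H]1O[Si](CC)(CC)CC | intermediate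
26 | CNP0296086.3, (3S)-4-[(2R)-3,3-dimethyloxiran-2-yl]-2-[(1S,2R,3R,4S,5S)-3-(angeloyloxy)-4,5-epoxy-2-hydroxy-4-methylcyclohexyl]but-1-en-3-yl angelate | C=C([C@H](C[C@H]1OC1(C)C)OC(=O)/C(C)=C\C)[C@@H]1C[C@@H]2O[C@]2(C)[C@H](OC(=O)/C(C)=C\C)[C@@H]1O | target

## Step count and risks

Total: 16 steps. Longest linear sequence: 16 steps from (R)-carvone 1; compounds 10 and 16 are purchased.

**Step 10 (key step).** The most likely failure is poor facial discrimination at C10, because a tertiary zinc alkoxide may not adopt the tartrate-bridged geometry established for primary allylic alkoxides. If the cycloaddition is slow, dimerisation of the nitrile oxide to the furoxan would follow. The fallback relays C10 from a sacrificial carbinol stereocentre under magnesium chelation. Setting out from 15, the nitrile oxide is generated (EtMgBr, i-PrOH, CH2Cl2, 0 °C) in the presence of the magnesium alkoxide of (S)-but-3-en-2-ol (C=C[C@H](C)O). Chelation of the dipole oxygen to the alkoxide magnesium, with the allylic hydrogen eclipsing the alkene, should deliver the syn adduct, the (5S)-isoxazolinyl (S)-ethanol F1. Dess–Martin periodinane should then give the 5-acetylisoxazoline F2, and MeMgBr with anhydrous CeCl3 at −78 °C (to suppress enolisation at C10) adds the second methyl group and returns to 18.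

**Step 2.** The inversion may be eroded by epimerisation of the axial α-ketol to the trans isomer during formate removal, or elimination may compete with displacement at the α-keto carbon. The fallback keeps the inverted oxygen acylated until the ketone is gone. From 4, Mitsunobu reaction with 4-nitrobenzoic acid gives the cis 4-nitrobenzoate F3. Luche reduction gives the allylic alcohol F4, VO(acac)2 with t-BuOOH gives the epoxy alcohol F5, and Yamaguchi angeloylation gives the angelate nitrobenzoate F6. Mg(OMe)2 in MeOH removes the activated aryl ester to give the hydroxy angelate F7, and TESCl with imidazole returns to 11.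

**Step 7.** The ene step may lose regiocontrol by abstracting the C1 methine hydrogen instead of a methyl hydrogen, and selenous acid may cleave the silyl ether or open the epoxide. The fallback is an ene-type chlorination. From 11, Ca(OCl)2 with CO2 in CH2Cl2–H2O at 0 °C should give the allylic chloride F8; chlorine enters at the former methylene carbon and the former methyl becomes the new methylene, which is constitutionally the same 2-substituted allyl unit. Trimethylamine N-oxide in DMSO at rt then oxidises F8 to enal 13.

**Step 12.** Hydride transfer to the cross-conjugated ketone may be slow, which would let conjugate addition of the C10 hydroxyl to C14 (tetrahydropyranone formation) or migration of the acetyl group from O10 to O8 compete. The fallback is a Saksena–Evans reduction. From 20, Me4NBH(OAc)3 in MeCN–AcOH at −30 °C should give the anti triol F9 by intramolecular hydride delivery from the O10-bound borohydride. One equivalent of the angelic mixed anhydride is then expected to acylate the allylic O8 in preference to O10, which is flanked by the quaternary C11; this returns to 23 and by-passes 21 and 22.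

**Step 16.** The acid-labile 2,2-dimethyloxirane may be opened by HF or fluoride while the hindered silyl ether is still being cleaved. The fallback closes the side-chain epoxide last. From 23, mesylation gives 24, now isolated; HF·pyridine with pyridine removes the silyl ether to give the hydroxy mesylate F10; DBU in CH2Cl2 then closes the epoxide with inversion and arrives at 26.

## Further compounds

F1 | step 10 | (1S)-1-[(5S)-3-(1-Cy-ethenyl)-4,5-dihydro-1,2-oxazol-5-yl]ethanol | C=C(C1=NO[C@H]([C@H](C)O)C1)[C@@H]2C[C@@H]3O[C@]3(C)[C@H](OC(=O)/C(C)=C\C)[C@@H]2O[Si](CC)(CC)CC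
F2 | step 10 | 1-[(5S)-3-(1-Cy-ethenyl)-4,5-dihydro-1,2-oxazol-5-yl]ethanone | C=C(C1=NO[C@H](C(C)=O)C1)[C@@H]2C[C@@H]3O[C@]3(C)[C@H](OC(=O)/C(C)=C\C)[C@@H]2O[Si](CC)(CC)CC
F3 | step 2 | cis-6-(4-nitrobenzoyloxy)carvone, ring configuration as in 6 | C=C(C)[C@@H]1CC=C(C)C(=O)[C@@H]1OC(=O)c1ccc(cc1)[N+](=O)[O-]
F4 | step 2 | all-cis 2-methyl-5-(prop-1-en-2-yl)-6-(4-nitrobenzoyloxy)cyclohex-2-en-1-ol, configuration as in 8 | C=C(C)[C@@H]1CC=C(C)[C@H](O)[C@@H]1OC(=O)c1ccc(cc1)[N+](=O)[O-]
F5 | step 2 | all-cis 4,5-epoxy-4-methyl-1-(prop-1-en-2-yl)-2-(4-nitrobenzoyloxy)cyclohexan-3-ol, configuration as in 9 | C=C(C)[C@@H]1C[C@@H]2O[C@]2(C)[C@H](O)[C@@H]1OC(=O)c1ccc(cc1)[N+](=O)[O-]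
F6 | step 2 | all-cis 4,5-epoxy-4-methyl-1-(prop-1-en-2-yl)-2-(4-nitrobenzoyloxy)cyclohexan-3-yl angelate, configuration as in 11 | C=C(C)[C@@H]1C[C@@H]2O[C@]2(C)[C@H](OC(=O)/C(C)=C\C)[C@@H]1OC(=O)c1ccc(cc1)[N+](=O)[O-]
F7 | step 2 | all-cis 4,5-epoxy-2-hydroxy-4-methyl-1-(prop-1-en-2-yl)cyclohexan-3-yl angelate, configuration as in 11 | C=C(C)[C@@H]1C[C@@H]2O[C@]2(C)[C@H](OC(=O)/C(C)=C\C)[C@@H]1O
F8 | step 7 | 3-chloro-2-Cy-prop-1-ene (allylic chloride) | C=C(CCl)[C@@H]1C[C@@H]2O[C@]2(C)[C@H](OC(=O)/C(C)=C\C)[C@@H]1O[Si](CC)(CC)CC
F9 | step 12 | (3S,5S)-6-methyl-2-Cy-hept-1-ene-3,5,6-triol (anti triol) | C=C([C@@H](O)C[C@H](O)C(C)(C)O)[C@@H]1C[C@@H]2O[C@]2(C)[C@H](OC(=O)/C(C)=C\C)[C@@H]1O[Si](CC)(CC)CC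
F10 | step 16 | (3S,5S)-6-hydroxy-6-methyl-5-(methylsulfonyloxy)-2-[(1S,2R,3R,4S,5S)-3-(angeloyloxy)-4,5-epoxy-2-hydroxy-4-methylcyclohexyl]hept-1-en-3-yl angelate | C=C([C@@H](OC(=O)/C(C)=C\C)C[C@H](OS(C)(=O)=O)C(C)(C)O)[C@@H]1C[C@@H]2O[C@]2(C)[C@H](OC(=O)/C(C)=C\C)[C@@H]1O
A1 | alternative 1 | all-cis cyclohexenol with C2 4-methoxybenzyl ether and C7 Weinreb amide | CON(C)C(=O)[C@@H]1CC=C(C)[C@H](O)[C@@H]1OCc1ccc(OC)cc1
A2 | alternative 1 | acyclic (Z)-alkenyl iodide aldehyde carrying the C2 4-methoxybenzyl ether and the C7 Weinreb amide | CON(C)C(=O)[C@H](C/C=C(/C)I)[C@@H](OCc1ccc(OC)cc1)C=O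
A3 | alternative 2 | cis-fused diisopropyldioxasilolane cyclohexene with C7 ketone, C8 tert-butyldimethylsilyl ether and prenyl group | CC(C)=CC[C@H](O[Si](C)(C)C(C)(C)C)C(=O)[C@@H]1CC=C(C)[C@H](O[Si](C(C)C)(C(C)C)O2)[C@@H]12
A4 | alternative 2 | diisopropylsilylene-tethered triene: (E)-2-methylbuta-1,3-dienyl ether and (Z)-β-silyloxy enone | CC(C)=CC[C@H](O[Si](C)(C)C(C)(C)C)C(=O)/C=C\O[Si](C(C)C)(C(C)C)O/C=C(\C)C=C
A5 | alternative 3 | all-cis 4-methyl-2,3-bis(triethylsilyloxy)cyclohex-4-enecarboxylic acid | OC(=O)[C@@H]1CC=C(C)[C@H](O[Si](CC)(CC)CC)[C@@H]1O[Si](CC)(CC)CC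
A6 | alternative 3 | 6-ethenyl-6-methyl-4,5-bis(triethylsilyloxy)oxan-2-one, silyloxy groups cis to each other and to the methyl group | O=C1C[C@@H](O[Si](CC)(CC)CC)[C@@H](O[Si](CC)(CC)CC)[C@](C)(C=C)O1
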